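## The problem

Asterriquinone I (23) is a 2,5-dimethoxy-1,4-benzoquinone whose two remaining ring carbons, para to each other, each carry a 3-indolyl group, and the two indoles differ. Indole A has a 1,1-dimethylallyl group on C2, which crowds the C3 position through which it is joined to the quinone. Indole B is unsubstituted in its pyrrole ring but carries a 2-hydroxy-3-methylbut-3-enyl chain on C7. The only stereocentre is the R allylic carbinol of that chain; it is remote from everything else, so no other part of the molecule can control it, and it must be set by a catalyst on a small fragment and carried through. The fragile parts are the methoxyquinone (a doubly vinylogous ester open to hydroxide and other nucleophiles), the secondary allylic alcohol (oxidised by the reagents that aromatise indolines, ionised by strong acid), the acid-sensitive alkenes and the two free N–H groups. C7 is the indole position least accessible by substitution chemistry, so the chain is best built in while the benzene ring is made. The structure allows this: the benzene ring of indole B has a single substituent, on C7, and C7 is bonded to C7a, the carbon attached to nitrogen. C7a and C7 can therefore be the two carbons of an ynamide, C3a and C4 a terminal alkyne tied to nitrogen through the C2–C3 ethylene unit, and C5 and C6 the two carbons of acetylene.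

## Retrosynthesis

**O–Si and C–OMe bonds of 23.** The carbinol is kept as its silyl ether 22 until the last step, and the two methoxy groups of 22 are traced to the two chlorines of dichloroquinone 21. Carrying chlorine rather than methoxy through the quinone assembly is deliberate: chlorine activates the quinone towards conjugate addition and blocks positions 2 and 5, so the two indoles can only enter at 3 and 6. The forward steps must exchange both chlorides without hydrolysing the product and remove silicon without base.

**C6(quinone)–C3(indole B) bond of 21.** This cut gives the mono-indolyl quinone 19 and the silyl-protected indole B 13. Cutting the indole A bond last would be worse, because the hindered indole A needs mineral acid to add and the side chain of indole B would not tolerate it. With indole A in place first, 13 can be added under a weak carboxylic acid, and the only free quinone carbon of 19 is the one para to indole A.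

**C3(quinone)–C3(indole A) bond of 19.** This leads to 2-(1,1-dimethylallyl)indole 16 and 2,5-dichloro-1,4-benzoquinone 17. Indole 16 comes from indole 14 in one operation by C2 reverse prenylation, so nothing is gained by building indole A on the core.

**Oxidation level and N-substituent of 13.** The C2=C3 double bond is removed and the nitrogen sulfonylated, giving indoline 12 and then N-tosylindoline 11. This is the oxidation level and protecting group that a cyclotrimerisation with a saturated two-carbon tether delivers. The forward steps are a reductive N–S cleavage and a dehydrogenation, both mild enough for the silyl ether and the isolated alkene.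

**Benzene ring of 11 (key disconnection).** Cutting C3a–C7a, C4–C5 and C6–C7 opens both rings and gives the ynamide diyne 9 and acetylene 10. The alternative of attaching a five-carbon chiral chain to C7 of a preformed bicyclic nucleus needs a directing group, an enantiopure electrophile and control of its site of attack. The alkyne cyclotrimerisation instead places the chain by connectivity: the substituent on the ynamide terminus can only become C7. Precursor 9 is acyclic and has the stereocentre already in place. The forward reaction must favour cross- over self-cyclotrimerisation and leave the 1,1-disubstituted alkene alone.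

**N–C(sp) bond of 9.** This cut gives bromoalkyne 6 and sulfonamide 8, to be joined by copper-catalysed N-alkynylation. It is the ynamide synthesis that accepts an alkyl-substituted alkyne and a silyl ether. Sulfonamide 8 is the tosyl derivative of but-3-yn-1-amine 7.

**C3–C4 bond of the hexenynol.** Bromoalkyne 6 is the brominated, silylated form (via 5) of (3R)-2-methylhex-1-en-5-yn-3-ol 4. Cutting the bond between the carbinol carbon and the propargylic CH2 gives methacrolein 1 and the allenylboronate 2. This one bond formation supplies the isopropenyl carbinol, the alkyne and the stereocentre together. It is done under catalyst control because no neighbouring stereocentre exists.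

## Roads not taken

Alternative 1: The cut runs through the quinone ring itself, at the bond between one carbonyl carbon and the carbon bearing indole A. The precursor is the squarate-derived cyclobutenone A1, a 4-hydroxy-2-methoxycyclobutenone with N-SEM indole B on C3 and a 1-methoxy-2-(indole A)vinyl group on C4. On heating, a four-electron ring opening and a six-electron ring closure with tautomerisation would give hydroquinone A2, which a mild oxidant takes to the quinone.
- Merits: both methoxy groups arrive with the building blocks, the para pattern follows from connectivity, and no acid meets the side chain. In these respects it is better than the chosen plan, which must exchange two chlorides on a sensitive quinone.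
- Weak points:
  - In making A1, the alkenyl nucleophile must add to the carbonyl next to the indolyl-bearing ring carbon and not to the one next to the methoxy-bearing carbon.
  - That nucleophile sits beside the bulky 2-(1,1-dimethylallyl)indole.
  - Both indoles need N-protection, and freeing two N-SEM indoles needs hot fluoride or strong Lewis acid in the presence of a methoxyquinone and an allylic alcohol.
  - The plan does not say how indole B and its stereocentre are made; something like 13 would still be required.
- Comparison: against the elegance of A2, the chosen plan offers a core assembly from unprotected indoles in three known operations, and it spends its key step on the C7 chain and the stereocentre.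

Alternative 2: Indole A is made last, on the finished core, by cutting its C3–C3a and N1–C2 bonds. This leads to 2-iodoaniline A3 and the aryl alkyne A4, a 2,5-dimethoxy-3,6-bis(methoxymethoxy)benzene carrying silyl-protected indole B and a 3,3-dimethylpent-4-en-1-ynyl group para to each other. In a Larock heteroannulation under Pd(OAc)2, oxidative addition of A3 to zerovalent palladium, syn-carbopalladation of the alkyne and C–N reductive elimination would give A5. Removal of the acetal groups and oxidation would then give the quinone.
- Merits: the crowded C3 of indole A never has to act as a nucleophile, and a bulky tertiary alkyl group normally ends up next to nitrogen, as required. A5 is also better in that the core stays at the robust arene level until the end.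
- Weak points:
  - The alkyne lies between a quaternary carbon and a di-ortho-substituted arene and may not insert.
  - With two large flanking groups, the regiochemistry is not assured.
  - The terminal vinyl group can enter Heck pathways.
  - The hexasubstituted benzene A4 needs a long sequence of cross-couplings.
  - Acidic removal of two methoxymethyl ethers endangers the silyl ether and the alkenes.
  - Indole B again has to be supplied.
- Comparison: in the chosen plan the hindered indole 16 is a one-step compound and its union with 17 under mineral acid is a known reaction type, so the late indole synthesis gains little.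

Alternative 3: The quinone ring is cut into two indolylpyruvate units, as in the biosynthesis, at the two ring bonds that join each carboxyl carbon to the indolyl-bearing carbon of the other unit. The enolate of the indole B pyruvate ester A6 would attack the lactone carbonyl of dioxolanone A7, the masked enol of the indole A pyruvic acid. The enolate released by that acylation would then close onto the ester (Claisen then Dieckmann condensation) to give dihydroxyquinone A8.
- Merits: this is the most direct assembly of the core, without halogenated quinones, acid or oxidant. The masking differentiates the two units, so cross-coupling is built into the reagents. It is more convergent than the chosen plan.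
- Weak points:
  - The Dieckmann nucleophile is the carbon next to the 2-(1,1-dimethylallyl)indole and is badly hindered.
  - A6 can self-condense.
  - A8 is at the dihydroxy level and needs a double O-methylation.
  - Two N-SEM groups must be removed from a quinone.
  - Each pyruvate costs several steps from its indole.
  - The indole B problem is untouched.
- Comparison: on operations for the core the two plans are about level. The chosen plan answers with unprotected indoles, a first union known to accept the hindered indole, and a methoxide exchange that reaches the dimethyl ether directly.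

Key step: step 6

Assumption: (R)-TRIP is taken to deliver the R carbinol from methacrolein through the same closed transition state as with aryl and alkenyl aldehydes; if the sense is reversed, the S acid is used and nothing else changes.
Assumption: compounds 1, 2, 7, 10, 14 and 17 and all reagents (including 9-BBN and 3-methylbuta-1,2-diene) are taken as commercial.

## Route

Step 1
Reactants: 1 methacrolein; 2 allenylboronic acid pinacol ester
Product: 4 (3R)-2-methylhex-1-en-5-yn-3-ol, via pinacol borate ester 3 (not isolated)
Conditions: (R)-TRIP (10 mol%), 4 Å MS, toluene, −20 °C; aq. NaHCO3 work-up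
Reagents that add atoms: none
Why: Chiral phosphoric acid-catalysed allenylboration (asymmetric propargylation): the acid binds the boronate oxygen and the formyl group in a closed six-membered SE2' transition state, so the allenyl group is delivered as a propargyl group and the 3,3'-aryl groups of the catalyst select the aldehyde face that gives the R carbinol. Work-up hydrolyses borate 3; alkenyl aldehydes are within the known scope.

Step 2
Reactants: 4 (3R)-2-methylhex-1-en-5-yn-3-ol
Product: 5 tert-butyldimethyl{[(3R)-2-methylhex-1-en-5-yn-3-yl]oxy}silane
Conditions: TBSCl, imidazole, DMF, 0 °C to rt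
Reagents that add atoms: tert-butyldimethylsilyl chloride, CC(C)(C)[Si](C)(C)Cl
Why: Standard imidazole-mediated silylation of a secondary alcohol. The TBS ether is chosen to survive copper, rhodium, Mg/MeOH, MnO2 and methoxide and to leave under buffered fluoride at the end; it also removes the volatility of 4.

Step 3
Reactants: 5 tert-butyldimethyl{[(3R)-2-methylhex-1-en-5-yn-3-yl]oxy}silane
Product: 6 {[(3R)-6-bromo-2-methylhex-1-en-5-yn-3-yl]oxy}(tert-butyl)dimethylsilane
Conditions: NBS, AgNO3 (10 mol%), acetone, rt, dark
Reagents that add atoms: N-bromosuccinimide, O=C1CCC(=O)N1Br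
Why: Silver-catalysed electrophilic bromination of a terminal alkyne through the silver acetylide, which under these conditions is much faster than any reaction of NBS with the 1,1-disubstituted alkene.

Step 4
Reactants: 7 but-3-yn-1-amine
Product: 8 N-(but-3-yn-1-yl)-4-methylbenzenesulfonamide
Conditions: TsCl, Et3N, CH2Cl2, 0 °C to rt
Reagents that add atoms: 4-methylbenzenesulfonyl chloride, Cc1ccc(cc1)S(=O)(=O)Cl
Why: Sulfonylation of a primary amine; the tosyl group makes the N–H acidic enough for the copper coupling and stabilises the ynamide.

Step 5
Reactants: 6 {[(3R)-6-bromo-2-methylhex-1-en-5-yn-3-yl]oxy}(tert-butyl)dimethylsilane; 8 N-(but-3-yn-1-yl)-4-methylbenzenesulfonamide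
Product: 9 N-(but-3-yn-1-yl)-N-[(4R)-4-(tert-butyldimethylsilyloxy)-5-methylhex-5-en-1-yn-1-yl]-4-methylbenzenesulfonamide
Conditions: CuSO4·5H2O (10 mol%), 1,10-phenanthroline (20 mol%), K3PO4, toluene, 70 °C
Reagents that add atoms: none
Why: Copper-catalysed N-alkynylation of a sulfonamide with a 1-bromoalkyne (Ullmann-type amidation at an sp carbon), the standard ynamide synthesis, which is also used for sulfonamides that carry a second alkyne in the N-substituent. The weak base and moderate temperature leave the silyl ether and the stereocentre untouched.

Step 6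
Reactants: 9 N-(but-3-yn-1-yl)-N-[(4R)-4-(tert-butyldimethylsilyloxy)-5-methylhex-5-en-1-yn-1-yl]-4-methylbenzenesulfonamide; 10 acetylene
Product: 11 7-[(2R)-2-(tert-butyldimethylsilyloxy)-3-methylbut-3-en-1-yl]-1-(4-methylbenzenesulfonyl)-2,3-dihydro-1H-indole
Conditions: RhCl(PPh3)3 (5 mol%), C2H2 (1 atm), toluene, 20–40 °C, slow addition of 9
Reagents that add atoms: none
Why: This is a [2+2+2] alkyne cyclotrimerisation of a nitrogen-tethered ynamide diyne with a monoalkyne under RhCl(PPh3)3, the known route to N-sulfonyl indolines. After loss of a phosphine, monovalent rhodium binds both alkynes of 9 and oxidative cyclisation joins the nitrogen-bound ynamide carbon to the internal carbon of the butynyl alkyne (C7a–C3a), giving a rhodacyclopentadiene of trivalent rhodium; the five-membered ring is thus closed by metal-templated oxidative coupling across the N–CH2–CH2 tether. Acetylene then inserts into a Rh–C bond and C–C reductive elimination closes the benzene ring, forming C4–C5 and C6–C7 and returning monovalent rhodium. No stereocentre is formed, and the silylated carbinol, two bonds from the reacting alkyne, is a spectator. Regiochemistry needs no control, because the tether fixes the ynamide terminus as C7 and acetylene is symmetric. The selectivity needed is cross- over self-cyclotrimerisation, secured by an acetylene-saturated solution and slow addition of 9; the substituted ynamide terminus also makes 9 a poor monoalkyne partner for its own metallacycle. The 1,1-disubstituted alkene is hindered and stands in a 1,5-enyne relationship, so it should not compete for the metallacycle.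

Step 7
Reactants: 11 7-[(2R)-2-(tert-butyldimethylsilyloxy)-3-methylbut-3-en-1-yl]-1-(4-methylbenzenesulfonyl)-2,3-dihydro-1H-indole
Product: 12 7-[(2R)-2-(tert-butyldimethylsilyloxy)-3-methylbut-3-en-1-yl]-2,3-dihydro-1H-indole
Conditions: Mg turnings, MeOH, sonication, rt
Reagents that add atoms: none
Why: Reductive N–S cleavage of an N-aryl sulfonamide by single-electron transfer from magnesium in methanol; the isolated alkene and the silyl ether are inert to these conditions.

Step 8
Reactants: 12 7-[(2R)-2-(tert-butyldimethylsilyloxy)-3-methylbut-3-en-1-yl]-2,3-dihydro-1H-indole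
Product: 13 7-[(2R)-2-(tert-butyldimethylsilyloxy)-3-methylbut-3-en-1-yl]-1H-indole
Conditions: MnO2 (activated, excess), CH2Cl2, rt
Reagents that add atoms: none
Why: Dehydrogenation of an indoline to the indole with activated MnO2, driven by aromatisation and known for 7-alkylindolines; the carbinol is silylated, so no allylic alcohol is exposed to the oxidant.

Step 9
Reactants: 14 indole
Product: 16 2-(2-methylbut-3-en-2-yl)-1H-indole, via 3-chloro-3H-indole 15 (not isolated)
Conditions: t-BuOCl, Et3N, THF, −78 °C; then B-prenyl-9-BBN (from 9-BBN and 3-methylbuta-1,2-diene, THF), −78 °C to rt; aq. K2CO3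
Reagents that add atoms: B-prenyl-9-BBN, CC(C)=CCB1C2CCCC1CCC2 (made in the flask from 3-methylbuta-1,2-diene, CC(C)=C=C, and 9-BBN)
Why: Reverse prenylation of an indole through its chloroindolenine: C3 chlorination gives 15, whose C=N bond is allylborated through a six-membered transition state with allylic transposition, so the tertiary carbon bonds to C2. Loss of HCl and hydrolysis of the N–B bond restore the indole.

Step 10
Reactants: 16 2-(2-methylbut-3-en-2-yl)-1H-indole; 17 2,5-dichloro-1,4-benzoquinone
Product: 19 2,5-dichloro-3-[2-(2-methylbut-3-en-2-yl)-1H-indol-3-yl]cyclohexa-2,5-diene-1,4-dione, via dichlorohydroquinone 18 (not isolated)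
Conditions: conc. HCl (cat.), THF, rt; then DDQ, rt
Reagents that add atoms: none
Why: Acid-promoted conjugate (Friedel–Crafts/Michael) addition of indole C3 to an unsubstituted carbon of the protonated quinone, followed by DDQ oxidation of hydroquinone 18. Mineral acid is used because C3 is flanked by the tertiary alkyl group, and mono-addition is favoured because the indolyl quinone is a weaker acceptor than 17.

Step 11
Reactants: 19 2,5-dichloro-3-[2-(2-methylbut-3-en-2-yl)-1H-indol-3-yl]cyclohexa-2,5-diene-1,4-dione; 13 7-[(2R)-2-(tert-butyldimethylsilyloxy)-3-methylbut-3-en-1-yl]-1H-indole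
Product: 21 3-{7-[(2R)-2-(tert-butyldimethylsilyloxy)-3-methylbut-3-en-1-yl]-1H-indol-3-yl}-2,5-dichloro-6-[2-(2-methylbut-3-en-2-yl)-1H-indol-3-yl]cyclohexa-2,5-diene-1,4-dione, via bis-indolyl hydroquinone 20 (not isolated)
Conditions: AcOH, rt to 40 °C; then DDQ, THF, rt
Reagents that add atoms: none
Why: Second acid-promoted conjugate addition of an indole to a chloroquinone: the only C–H carbon left in 19 is para to indole A, so the regiochemistry is fixed. Acetic acid is enough for the unhindered C3 of 13 and spares the silyl ether and the allylic system; DDQ reoxidises 20.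

Step 12
Reactants: 21 3-{7-[(2R)-2-(tert-butyldimethylsilyloxy)-3-methylbut-3-en-1-yl]-1H-indol-3-yl}-2,5-dichloro-6-[2-(2-methylbut-3-en-2-yl)-1H-indol-3-yl]cyclohexa-2,5-diene-1,4-dione
Product: 22 3-{7-[(2R)-2-(tert-butyldimethylsilyloxy)-3-methylbut-3-en-1-yl]-1H-indol-3-yl}-2,5-dimethoxy-6-[2-(2-methylbut-3-en-2-yl)-1H-indol-3-yl]cyclohexa-2,5-diene-1,4-dione
Conditions: NaOMe, MeOH/THF (anhydrous), 0 °C to rt
Reagents that add atoms: sodium methoxide, C[O-].[Na+]
Why: Addition–elimination (vinylogous acyl substitution) of methoxide at both chlorine-bearing quinone carbons, a standard conversion of haloquinones into methoxyquinones; without water the reaction should stop at the dimethyl ether.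

Step 13
Reactants: 22 3-{7-[(2R)-2-(tert-butyldimethylsilyloxy)-3-methylbut-3-en-1-yl]-1H-indol-3-yl}-2,5-dimethoxy-6-[2-(2-methylbut-3-en-2-yl)-1H-indol-3-yl]cyclohexa-2,5-diene-1,4-dione
Product: 23 asterriquinone I, 3-{7-[(2R)-2-hydroxy-3-methylbut-3-en-1-yl]-1H-indol-3-yl}-2,5-dimethoxy-6-[2-(2-methylbut-3-en-2-yl)-1H-indol-3-yl]cyclohexa-2,5-diene-1,4-dione
Conditions: HF·pyridine, pyridine, THF, 0 °C to rt
Reagents that add atoms: none
Why: Fluoride-mediated Si–O cleavage under buffered, non-basic conditions, which leave the methoxyquinone, the allylic alcohol and the stereocentre unchanged.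

## Compound list

1 | methacrolein (2-methylprop-2-enal) | CC(=C)C=O | starting material
2 | allenylboronic acid pinacol ester (4,4,5,5-tetramethyl-2-(propa-1,2-dien-1-yl)-1,3,2-dioxaborolane) | C=C=CB1OC(C)(C)C(C)(C)O1 | starting material
3 | 4,4,5,5-tetramethyl-2-{[(3R)-2-methylhex-1-en-5-yn-3-yl]oxy}-1,3,2-dioxaborolane (borate ester of 4, not isolated) | C#CC[C@@H](OB1OC(C)(C)C(C)(C)O1)C(=C)C | intermediate
4 | (3R)-2-methylhex-1-en-5-yn-3-ol | C#CC[C@@H](O)C(=C)C | intermediate
5 | tert-butyldimethyl{[(3R)-2-methylhex-1-en-5-yn-3-yl]oxy}silane | C#CC[C@@H](O[Si](C)(C)C(C)(C)C)C(=C)C | intermediate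
6 | {[(3R)-6-bromo-2-methylhex-1-en-5-yn-3-yl]oxy}(tert-butyl)dimethylsilane | BrC#CC[C@@H](O[Si](C)(C)C(C)(C)C)C(=C)C | intermediate
7 | but-3-yn-1-amine | C#CCCN | starting material
8 | N-(but-3-yn-1-yl)-4-methylbenzenesulfonamide | C#CCCNS(=O)(=O)c1ccc(C)cc1 | intermediate
9 | N-(but-3-yn-1-yl)-N-[(4R)-4-(tert-butyldimethylsilyloxy)-5-methylhex-5-en-1-yn-1-yl]-4-methylbenzenesulfonamide | C#CCCN(C#CC[C@@H](O[Si](C)(C)C(C)(C)C)C(=C)C)S(=O)(=O)c1ccc(C)cc1 | intermediate
10 | acetylene | C#C | starting material
11 | 7-[(2R)-2-(tert-butyldimethylsilyloxy)-3-methylbut-3-en-1-yl]-1-(4-methylbenzenesulfonyl)-2,3-dihydro-1H-indole | Cc1ccc(cc1)S(=O)(=O)N1CCc2cccc(C[C@@H](O[Si](C)(C)C(C)(C)C)C(=C)C)c12 | intermediate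
12 | 7-[(2R)-2-(tert-butyldimethylsilyloxy)-3-methylbut-3-en-1-yl]-2,3-dihydro-1H-indole | N1CCc2cccc(C[C@@H](O[Si](C)(C)C(C)(C)C)C(=C)C)c12 | intermediate
13 | 7-[(2R)-2-(tert-butyldimethylsilyloxy)-3-methylbut-3-en-1-yl]-1H-indole (silyl-protected indole B) | c1cc2cccc(C[C@@H](O[Si](C)(C)C(C)(C)C)C(=C)C)c2[nH]1 | intermediate
14 | indole | c1ccc2[nH]ccc2c1 | starting material
15 | 3-chloro-3H-indole (chloroindolenine, not isolated) | ClC1C=Nc2ccccc12 | intermediate
16 | 2-(2-methylbut-3-en-2-yl)-1H-indole (indole A) | C=CC(C)(C)c1cc2ccccc2[nH]1 | intermediate
17 | 2,5-dichloro-1,4-benzoquinone | O=C1C=C(Cl)C(=O)C=C1Cl | starting material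
18 | 2,5-dichloro-3-[2-(2-methylbut-3-en-2-yl)-1H-indol-3-yl]benzene-1,4-diol (not isolated) | C=CC(C)(C)c1[nH]c2ccccc2c1-c1c(Cl)c(O)cc(Cl)c1O | intermediate
19 | 2,5-dichloro-3-[2-(2-methylbut-3-en-2-yl)-1H-indol-3-yl]cyclohexa-2,5-diene-1,4-dione | C=CC(C)(C)c1[nH]c2ccccc2c1C1=C(Cl)C(=O)C=C(Cl)C1=O | intermediate
20 | 3-{7-[(2R)-2-(tert-butyldimethylsilyloxy)-3-methylbut-3-en-1-yl]-1H-indol-3-yl}-2,5-dichloro-6-[2-(2-methylbut-3-en-2-yl)-1H-indol-3-yl]benzene-1,4-diol (not isolated) | C=CC(C)(C)c1[nH]c2ccccc2c1-c1c(Cl)c(O)c(-c2c[nH]c3c(C[C@@H](O[Si](C)(C)C(C)(C)C)C(=C)C)cccc23)c(Cl)c1O | intermediate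
21 | 3-{7-[(2R)-2-(tert-butyldimethylsilyloxy)-3-methylbut-3-en-1-yl]-1H-indol-3-yl}-2,5-dichloro-6-[2-(2-methylbut-3-en-2-yl)-1H-indol-3-yl]cyclohexa-2,5-diene-1,4-dione | C=CC(C)(C)c1[nH]c2ccccc2c1C1=C(Cl)C(=O)C(c2c[nH]c3c(C[C@@H](O[Si](C)(C)C(C)(C)C)C(=C)C)cccc23)=C(Cl)C1=O | intermediate
22 | 3-{7-[(2R)-2-(tert-butyldimethylsilyloxy)-3-methylbut-3-en-1-yl]-1H-indol-3-yl}-2,5-dimethoxy-6-[2-(2-methylbut-3-en-2-yl)-1H-indol-3-yl]cyclohexa-2,5-diene-1,4-dione | C=CC(C)(C)c1[nH]c2ccccc2c1C1=C(OC)C(=O)C(c2c[nH]c3c(C[C@@H](O[Si](C)(C)C(C)(C)C)C(=C)C)cccc23)=C(OC)C1=O | intermediate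
23 | asterriquinone I, 3-{7-[(2R)-2-hydroxy-3-methylbut-3-en-1-yl]-1H-indol-3-yl}-2,5-dimethoxy-6-[2-(2-methylbut-3-en-2-yl)-1H-indol-3-yl]cyclohexa-2,5-diene-1,4-dione | C=CC(C)(C)c1[nH]c2ccccc2c1C1=C(OC)C(=O)C(c2c[nH]c3c(C[C@@H](O)C(=C)C)cccc23)=C(OC)C1=O | target

## Step count and risks

Total: 13 steps. Longest linear sequence: 10 steps (1, 2, 3, 5, 6, 7, 8, 11, 12, 13). Step 4 and steps 9–10 are side branches.

**Step 6 (key step).** The oxidative cyclisation is slowed by the substituent on the ynamide terminus, so self-trimerisation or oligomerisation through the free terminal alkyne of the diyne may outrun capture of acetylene; transfer of the gas into solution makes this worse on scale. Fallback: from 9, gaseous acetylene is replaced by vinyl acetate as a liquid two-carbon partner under a cationic rhodium catalyst ([Rh(cod)2]BF4/BINAP, CH2Cl2, rt to 40 °C). The alkene inserts into the same rhodacyclopentadiene to give the cyclohexadienyl acetate F1 (or its 5-yl regioisomer, not isolated), which loses acetic acid on the way to the arene. The same three bonds form, and the route is rejoined at 11.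

**Step 1.** An uncatalysed background allenylboration of the small, reactive enal may erode the enantioselectivity, and the volatile product may be lost on isolation (telescoping into step 2 limits the latter).

**Step 5.** Copper-mediated alkynyl–alkynyl coupling of the free terminal alkyne of 8 with bromoalkyne 6, or oxidative dimerisation of that alkyne, may compete with N-alkynylation. Fallback: from 8, double deprotonation and C-silylation (n-BuLi, 2.2 equiv, THF, −78 °C; TMSCl; aqueous work-up) give the silylalkyne sulfonamide F2. Coupling with 6 under the conditions of step 5 gives the C-silylated ynamide diyne F3, and K2CO3 in MeOH at rt removes the alkynyl silyl group without touching the ynamide or the TBS ether. The route is rejoined at 9.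

**Step 11.** Addition to the deactivated, hindered quinone 19 may be slow, and prolonged exposure to acid and then to DDQ may cause loss of the silyl group, ionisation of the allylic carbinol or over-oxidation of the electron-rich indoles. Fallback: a base-promoted union that avoids acid altogether. From 16, reaction with 2,3,5,6-tetrabromo-1,4-benzoquinone (bromanil) and Cs2CO3 in MeCN at rt replaces one bromide by addition–elimination and gives the tribromo indolylquinone F4. Indole 13 with Cs2CO3 then displaces the bromide para to the first indole, the position activated by the carbonyl that indole A does not deactivate, giving the dibromo bis-indolylquinone F5. NaOMe in MeOH/THF exchanges the two remaining bromides, and the route is rejoined at 22.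

**Step 12.** Exchange may stop after one chloride, or adventitious hydroxide may carry the product on to hydroxyquinones. Fallback: from 21, deliberate full hydrolysis (NaOH, MeOH/H2O, reflux) gives the dihydroxyquinone F6, whose two acidic vinylogous-acid hydroxyls are then methylated with TMSCHN2 in MeOH/toluene at rt. The route is rejoined at 22.

## Further compounds

F1 | step 6 | 7-[(2R)-2-(tert-butyldimethylsilyloxy)-3-methylbut-3-en-1-yl]-1-(4-methylbenzenesulfonyl)-2,3,5,6-tetrahydro-1H-indol-6-yl acetate (mixture at C6; not isolated) | CC(=O)OC1CC=C2CCN(S(=O)(=O)c3ccc(C)cc3)C2=C1C[C@@H](O[Si](C)(C)C(C)(C)C)C(=C)C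
F2 | step 5 | 4-methyl-N-[4-(trimethylsilyl)but-3-yn-1-yl]benzenesulfonamide | C[Si](C)(C)C#CCCNS(=O)(=O)c1ccc(C)cc1
F3 | step 5 | N-[(4R)-4-(tert-butyldimethylsilyloxy)-5-methylhex-5-en-1-yn-1-yl]-4-methyl-N-[4-(trimethylsilyl)but-3-yn-1-yl]benzenesulfonamide | C[Si](C)(C)C#CCCN(C#CC[C@@H](O[Si](C)(C)C(C)(C)C)C(=C)C)S(=O)(=O)c1ccc(C)cc1
F4 | step 11 | 2,3,5-tribromo-6-[2-(2-methylbut-3-en-2-yl)-1H-indol-3-yl]cyclohexa-2,5-diene-1,4-dione | C=CC(C)(C)c1[nH]c2ccccc2c1C1=C(Br)C(=O)C(Br)=C(Br)C1=O
F5 | step 11 | 2,5-dibromo-3-{7-[(2R)-2-(tert-butyldimethylsilyloxy)-3-methylbut-3-en-1-yl]-1H-indol-3-yl}-6-[2-(2-methylbut-3-en-2-yl)-1H-indol-3-yl]cyclohexa-2,5-diene-1,4-dione | C=CC(C)(C)c1[nH]c2ccccc2c1C1=C(Br)C(=O)C(c2c[nH]c3c(C[C@@H](O[Si](C)(C)C(C)(C)C)C(=C)C)cccc23)=C(Br)C1=O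
F6 | step 12 | 3-{7-[(2R)-2-(tert-butyldimethylsilyloxy)-3-methylbut-3-en-1-yl]-1H-indol-3-yl}-2,5-dihydroxy-6-[2-(2-methylbut-3-en-2-yl)-1H-indol-3-yl]cyclohexa-2,5-diene-1,4-dione | C=CC(C)(C)c1[nH]c2ccccc2c1C1=C(O)C(=O)C(c2c[nH]c3c(C[C@@H](O[Si](C)(C)C(C)(C)C)C(=C)C)cccc23)=C(O)C1=O
A1 | alternative 1 | 4-hydroxy-2-methoxy-4-[1-methoxy-2-(N-SEM indole A)vinyl]-3-(N-SEM, O-TBS indole B)cyclobut-2-en-1-one | COC1=C(c2cn(COCC[Si](C)(C)C)c3c(C[C@@H](O[Si](C)(C)C(C)(C)C)C(=C)C)cccc23)C(O)(C(OC)=Cc2c(C(C)(C)C=C)n(COCC[Si](C)(C)C)c3ccccc23)C1=O
A2 | alternative 1 | 2,5-dimethoxy-3-(N-SEM indole A)-6-(N-SEM, O-TBS indole B)benzene-1,4-diol | COc1c(O)c(-c2c(C(C)(C)C=C)n(COCC[Si](C)(C)C)c3ccccc23)c(OC)c(O)c1-c1cn(COCC[Si](C)(C)C)c2c(C[C@@H](O[Si](C)(C)C(C)(C)C)C(=C)C)cccc12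
A3 | alternative 2 | 2-iodoaniline | Nc1ccccc1I
A4 | alternative 2 | 1-(3,3-dimethylpent-4-en-1-yn-1-yl)-4-(O-TBS indole B)-2,5-dimethoxy-3,6-bis(methoxymethoxy)benzene | C=CC(C)(C)C#Cc1c(OC)c(OCOC)c(-c2c[nH]c3c(C[C@@H](O[Si](C)(C)C(C)(C)C)C(=C)C)cccc23)c(OC)c1OCOC
A5 | alternative 2 | 1-(indole A)-4-(O-TBS indole B)-2,5-dimethoxy-3,6-bis(methoxymethoxy)benzene | C=CC(C)(C)c1[nH]c2ccccc2c1-c1c(OC)c(OCOC)c(-c2c[nH]c3c(C[C@@H](O[Si](C)(C)C(C)(C)C)C(=C)C)cccc23)c(OC)c1OCOC
A6 | alternative 3 | methyl 3-(N-SEM, O-TBS indole B)-2-oxopropanoate | COC(=O)C(=O)Cc1cn(COCC[Si](C)(C)C)c2c(C[C@@H](O[Si](C)(C)C(C)(C)C)C(=C)C)cccc12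
A7 | alternative 3 | 2,2-dimethyl-5-[(N-SEM indole A)methylidene]-1,3-dioxolan-4-one | CC1(C)OC(=Cc2c(C(C)(C)C=C)n(COCC[Si](C)(C)C)c3ccccc23)C(=O)O1
A8 | alternative 3 | 2,5-dihydroxy-3-(N-SEM indole A)-6-(N-SEM, O-TBS indole B)-1,4-benzoquinone | C=CC(C)(C)c1n(COCC[Si](C)(C)C)c2ccccc2c1C1=C(O)C(=O)C(c2cn(COCC[Si](C)(C)C)c3c(C[C@@H](O[Si](C)(C)C(C)(C)C)C(=C)C)cccc23)=C(O)C1=O
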